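## Structural features

The target is a longipinane diester built on a cyclobutane (C4–C5–C11–C10) whose two diagonals are bridged on opposite faces. C4 and C11 are spanned by the enone unit C1(=O)–C2=C3(CH3), giving a verbenone-like bicyclo[3.1.1]heptenone. C5 and C10 are spanned by the chain C6(CH3)2–C7–C8–C9, giving a bicyclo[4.1.1]octane, so the seven-membered ring is counted through C4 or through C11. There are six stereocentres: the four contiguous cyclobutane carbons (C10 quaternary, with a methyl group), whose relative configuration is dictated by the double bridging, and the carbinol carbons C7 and C9, which are 1,3-related, trans, and each next to a quaternary carbon. The fragile elements are two different esters on hindered secondary alcohols (isovalerate on O7, E-tiglate on O9), the enone, and the pinene-type cyclobutane, which rearranges once a cation develops beside it. The real difficulties are the fully substituted, doubly bridged cyclobutane and the two differentiated trans oxygens on a bridge lying on a local mirror plane. That plane is broken only by the distant enone, so the substrate hardly distinguishes the faces of C7 and C9, and the absolute sense of the molecule is decided by which end of the enone bridge carries the carbonyl. The key step exploits the methylene C8 between C7 and C9: removing it leaves a cyclohexanone (C9=O flanked by methylene C7 and quaternary C10) in a tricyclo[4.4.0.0(2,7)]decane, and re-inserting it with migration of C7 restores the seven-membered ring.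

## Logic of the disconnections

19 to 18. The O9–acyl bond is cut last. The two esters differ, so one must go on alone. The forward step is an acylation of a hindered alcohol that already carries the other ester.

18 to 17. The O7–acyl bond and the C9–H bond are cut together. A β-hydroxy ketone can be turned into the anti-1,3-diol monoester in one intramolecular hydride transfer, which sets C9 from C7 and differentiates the two oxygens without protecting groups. The forward step needs the C7 oxygen to reach over the C9 carbonyl, which the 1,3-relationship on the bridge allows.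

17 to 15. The C7–O bond is cut back to the C7=C8 enone (through a C7–B bond). This removes the first carbinol centre. Because the bridge is locally symmetric, the forward step must be catalyst-controlled and must leave the C2=C3 enone alone.

15 to 14. The C7=C8 unsaturation is removed. The C9 ketone of 14 has only one enolisable side, so the forward dehydrogenation needs no regiocontrol.

14 to 12. C8 is excised, cutting C8–C9 and C7–C8. This changes the bridged seven-membered ring into a cyclohexanone and gives a tricyclo[4.4.0.0(2,7)]decane. The forward insertion must choose C7 over C10 as the migrating carbon and the saturated C9 carbonyl over the conjugated C1 carbonyl. For that reason 12 carries the enone and not a second saturated ketone. It must also be a single enantiomer: a racemate would leave the later chiral borylation to turn enantiomers into diastereomers and lose half of the material.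

12 to 11 to 9. The C2=C3 unsaturation and two C–CH3 bonds (C3–CH3 and one C6–CH3) are cut. This leaves a bis-enone in which both β-carbons need a methyl group, so one cuprate step serves both and no selection between the enones is required. Re-oxidation is regiospecific because C1 can enolise only toward C2.

9 to 7. The cyclobutane bond C5–C11 is cut to an enolate (C11) and an allylic bromide (C5) on a cis-fused bicyclic dienedione. The forward step needs the enolate regiochemistry fixed (enone, only one α′ site) and the leaving group on the face away from C11.

7 to 6 to 5 to 4. Three functional-group changes are undone: the C5–Br bond (from the alcohol with inversion), the C2=C3 enone (from the silyl enol ether), and the C5–H bond (from the carbonyl). The forward reduction must pick the C5 carbonyl over the C9 carbonyl, which their different neighbours (ring-fusion CH against quaternary C10) should secure.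

4 to 2 and 3. The bonds C10–C11 and C3–C4 are cut in a Diels–Alder sense. This reaches two achiral, simple partners and accounts for every ring carbon of 12. The forward step must set C10 and C4 absolutely and must join the CH2 terminus next to the oxygenated carbon of 2 to the methyl-bearing carbon of 3; both demands are met by a chiral Lewis acid. A route through a 2,2-disubstituted 1,3-diketone and a photochemical cyclobutanol was not adopted, because it brings α-cleavage, retro-Claisen opening, a bridgehead deoxygenation and no absolute control.

2 to 1. The O–Si bond is cut; the forward step is a silylation of the only enolisable position.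

## Other disconnections considered

Alternative 1: The cut is C4–C5, made on the seven-membered series. In the forward step a C4 carbonyl is excited, takes a hydrogen from C5, and the 1,4-biradical closes to the bridgehead cyclobutanol A1.
- In its favour: it turns an unactivated C5–H into the ring bond, and A1 already holds the seven-membered ring and both carbinol oxygens under different silyl groups.
- Against it here: the C4 hydroxyl is not in the target and cannot be dehydrated (bridgehead), so a radical deoxygenation at a hindered cyclobutyl position is needed. The excited carbonyl sits next to quaternary C10, which invites α-cleavage. C8 offers a competing γ-hydrogen. The flexible ring must populate the one reactive conformer. The ketal, the C3 stereocentre and the later C2=C3 dehydrogenation add steps.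
- Comparison: structurally A1 is further advanced than 9. Mechanistically the biradical closure is less predictable than the stereospecific SN2 closure of step 6 and leaves a superfluous oxygen. In step count the chosen plan is shorter and needs no protecting groups.
- Where it is equal or better: it is the better in needing no diazo reagent and no migratory selectivity, and the equal in differentiating O7 from O9.

Alternative 2: The cut is C5–C11, made by deleting the nitrogen of a pyrrolidine. In the forward step N-amination gives a 1,1-diazene, loss of N2 gives a 1,4-biradical, and collapse gives the cyclobutane A2.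
- In its favour: the contraction is stereoretentive and modular, and the C9 centre is already present.
- Against it here: A2 contains neither bridge. The enone ring and the seven-membered ring (C7–C8 bond, then removal of the C8 oxygen) must be closed afterwards on a strained, fully substituted cyclobutane. The biradical can fragment to two alkenes, more so with the quaternary C10. Three kinds of protecting group are carried.
- Comparison: structurally the chosen plan closes the cyclobutane last, from a cis-fused bicycle that holds C5 and C11 together; A2 makes it first and then needs two annulations. Mechanistically it is a biradical collapse against an enolate alkylation. In step count the alternative is much longer.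
- Where it is equal or better: it is the equal in stereochemical fidelity at the four cyclobutane carbons, and the better in avoiding strong base on an enone with an acidic γ-hydrogen.

Alternative 3: The cut is C10–C11. In the forward step the alkoxide at C1 of a 1-hydroxynorbornene drives the one-carbon bridge C10 from C1 to the mesylate-bearing C11, which gives the protected longipinenone A3.
- In its favour: one stereospecific shift forms the cyclobutane and the enone ring, and A3 already carries O7 and O9 under orthogonal groups, so the endgame is two deprotection–acylation pairs.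
- Against it here: the rearrangement substrate needs a bridgehead alcohol, an endo mesylate and the seven-membered ring in place. The intramolecular Diels–Alder reaction that would give it must close a seven-membered tether from a 5,5-disubstituted cyclopentadiene. Fragmentation or migration of the other bridge can compete.
- Comparison: both plans close the cyclobutane by a stereospecific polar displacement at a carbon beside the enone carbonyl. The alternative spends its steps before the rearrangement, the chosen plan after ring closure (steps 9 to 13).
- Where it is equal or better: it is the equal in stereospecificity, and the better in its endgame, which needs no ring expansion and no late oxygenation.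

Key step: step 9

Assumptions: atom numbers C1 to C11 are those of the longipinane skeleton used above and are kept for all intermediates, including the lower homologues that lack C8. The (R)-oxazaborolidine of step 2 and the ligand antipode of step 11 are written as the ones expected to give the required face; if the facial models assign it to the mirror-image catalyst or ligand (both commercial), that one is used.

Step 1
Reactants: 1 but-3-en-2-one
Product: 2 2-[tri(propan-2-yl)silyloxy]buta-1,3-diene
Conditions: TIPSOTf, Et3N, Et2O, 0 °C to rt
Reagents that add atoms: tri(propan-2-yl)silyl trifluoromethanesulfonate, CC(C)[Si](OS(=O)(=O)C(F)(F)F)(C(C)C)C(C)C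
Why: Soft enolisation and O-silylation of a methyl ketone with a silyl triflate and an amine; only the methyl group can be deprotonated, so the 2-silyloxydiene should be the single product.

Step 2
Reactants: 2 2-[tri(propan-2-yl)silyloxy]buta-1,3-diene; 3 2,5-dimethylcyclohexa-2,5-diene-1,4-dione
Product: 4 (4aS,8aR)-2,4a-dimethyl-6-[tri(propan-2-yl)silyloxy]-4a,5,8,8a-tetrahydronaphthalene-1,4-dione
Conditions: 2 (1.5 equiv), (R)-1-(2-methylphenyl)-3,3-diphenyltetrahydro-1H,3H-pyrrolo[1,2-c][1,3,2]oxazaborole (20 mol %), Tf2NH (20 mol %), CH2Cl2, −78 °C
Reagents that add atoms: none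
Why: Diels–Alder reaction of a quinone under chiral cationic oxazaborolidine catalysis, a known reaction type. The boron should bind the carbonyl of 3 on the side of its vinylic α-C–H, so the CH2 terminus next to the silyloxy carbon of 2 bonds to the methyl-bearing β-carbon and makes C10 quaternary (the Lewis-acid orientation, opposite to the uncatalysed one). Suprafacial addition fixes C10–CH3 and C4–H cis, and the catalyst face sets their absolute configuration.

Step 3
Reactants: 4 (4aS,8aR)-2,4a-dimethyl-6-[tri(propan-2-yl)silyloxy]-4a,5,8,8a-tetrahydronaphthalene-1,4-dione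
Product: 5 (4R,4aR,8aS)-4-hydroxy-3,8a-dimethyl-7-[tri(propan-2-yl)silyloxy]-4a,5,8,8a-tetrahydronaphthalen-1(4H)-one
Conditions: NaBH4 (1.0 equiv), CeCl3·7H2O, MeOH–CH2Cl2, −78 °C
Reagents that add atoms: none
Why: Luche 1,2-reduction. The C5 carbonyl lies next to the ring-fusion CH and is not in vinylogous conjugation with the ring methyl, so it should be less hindered and more electrophilic than the C9 carbonyl next to quaternary C10. Hydride should enter from the convex face, which puts the hydroxyl on the face of the silyloxycyclohexene ring; the silyl enol ether is inert.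

Step 4
Reactants: 5 (4R,4aR,8aS)-4-hydroxy-3,8a-dimethyl-7-[tri(propan-2-yl)silyloxy]-4a,5,8,8a-tetrahydronaphthalen-1(4H)-one
Product: 6 (4R,4aR,8aS)-4-hydroxy-3,8a-dimethyl-4,4a,8,8a-tetrahydronaphthalene-1,7-dione
Conditions: Pd(OAc)2 (1.2 equiv), MeCN, 40 °C
Reagents that add atoms: none
Why: Saegusa–Ito oxidation: silicon-to-palladium exchange gives the C2 palladium enolate and β-hydride loss from C3 releases the C2=C3 enone at the position fixed by the cycloaddition. The enone is needed so that C1 can enolise only toward C11 in step 6; the allylic alcohol should survive base-free divalent palladium.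

Step 5
Reactants: 6 (4R,4aR,8aS)-4-hydroxy-3,8a-dimethyl-4,4a,8,8a-tetrahydronaphthalene-1,7-dione
Product: 7 (4S,4aR,8aS)-4-bromo-3,8a-dimethyl-4,4a,8,8a-tetrahydronaphthalene-1,7-dione
Conditions: CBr4, PPh3, CH2Cl2, 0 °C
Reagents that add atoms: tetrabromomethane, BrC(Br)(Br)Br
Why: Appel reaction: bromide displaces the oxyphosphonium group by SN2, so bromine should end on the convex face, anti to C11; conjugation of the allyl unit with the C9 carbonyl disfavours ionisation and allylic transposition. Bromide exchange can epimerise C5, and only the convex bromide can close in step 6, so this configuration is self-correcting.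

Step 6
Reactants: 7 (4S,4aR,8aS)-4-bromo-3,8a-dimethyl-4,4a,8,8a-tetrahydronaphthalene-1,7-dione
Product: 9 (1S,2R,6S,7R)-2,5-dimethyltricyclo[4.4.0.0(2,7)]deca-4,9-diene-3,8-dione, via lithium C11 enolate 8 (not isolated)
Conditions: LDA (1.05 equiv), THF, −78 °C; then DMPU, −78 to 0 °C
Reagents that add atoms: none
Why: Intramolecular enolate alkylation, the classical closure of the cyclobutane of tricyclo[4.4.0.0(2,7)]decanes from cis-fused decalone sulfonates or halides. Kinetic deprotonation of the enone at C11 (its only α′ site) is followed by 4-exo-tet SN2 attack on allylic C5 from the concave face; O-alkylation is excluded because the enolate oxygen points away from C5. C11 follows from the cis ring fusion and C5 from the inversion, and quaternary C10 keeps either ring from aromatising.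

Step 7
Reactants: 9 (1S,2R,6S,7R)-2,5-dimethyltricyclo[4.4.0.0(2,7)]deca-4,9-diene-3,8-dione
Product: 11 (1S,2R,6S,7R,10R)-2,5,5,10-tetramethyltricyclo[4.4.0.0(2,7)]decane-3,8-dione, via bis(trimethylsilyl enol ether) 10 (not isolated)
Conditions: Me2CuLi (5 equiv, from MeLi and CuI), TMSCl, THF, −78 to 0 °C; then 1 M HCl, THF, rt
Reagents that add atoms: lithium dimethylcuprate (Me2CuLi), [Li+].C[Cu-]C
Why: TMSCl-accelerated conjugate addition of a Gilman cuprate to both enones, as known for apoverbenone- and verbenone-type bicyclo[3.1.1]heptenones. C3 receives the methyl of the enone bridge and C6 its second methyl, so the two enones need not be told apart. The C3 methyl should enter anti to the C10 methyl; this centre becomes sp2 again in step 8.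

Step 8
Reactants: 11 (1S,2R,6S,7R,10R)-2,5,5,10-tetramethyltricyclo[4.4.0.0(2,7)]decane-3,8-dione
Product: 12 (1S,2R,6R,7R)-5,7,10,10-tetramethyltricyclo[4.4.0.0(2,7)]dec-4-ene-3,8-dione
Conditions: IBX (2.5 equiv), DMSO–fluorobenzene, 75 °C
Reagents that add atoms: none
Why: IBX dehydrogenation of a ketone through its enol. The C1 ketone can enolise only toward C2 because C11 is a cyclobutane bridgehead, and the C9 ketone has no β-hydrogen (C6 and C10 are quaternary), so only the C2=C3 enone should form.

Step 9
Reactants: 12 (1S,2R,6R,7R)-5,7,10,10-tetramethyltricyclo[4.4.0.0(2,7)]dec-4-ene-3,8-dione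
Product: 14 (1R,2R,7S,8R)-2,6,6,11-tetramethyltricyclo[5.4.0.0(2,8)]undec-10-ene-3,9-dione, via C8-trimethylsilyl ketone 13 (not isolated)
Conditions: TMSCHN2 (1.5 equiv), AlMe3 (2.2 equiv), CH2Cl2, −78 to −30 °C; then 1 M HCl, THF, rt
Reagents that add atoms: (trimethylsilyl)diazomethane, C[Si](C)(C)C=[N+]=[N-]
Why: Lewis-acid-promoted homologation of a ketone with (trimethylsilyl)diazomethane, a known one-carbon ring expansion of cyclohexanones of the Tiffeneau–Demjanov type. The aluminium-activated C9 carbonyl adds the diazo carbon, and loss of N2 from the betaine is concerted with a 1,2-shift of C7 from C9 to the new carbon C8, so C8–C9 and C7–C8 form while C7–C9 breaks. No additional ring is closed: the ring count stays at three and the six-membered ring through C9, C7, C6, C5 and C10 grows to seven members by insertion. The α-silyl ketone 13 is protodesilylated by acid, so no stereocentre is created and C4, C5, C10 and C11 are untouched. Two selectivities are needed: migration of C7 over C10 and reaction at C9 over C1. With the bulky silyl diazoalkane the less substituted α-carbon is the one that can lie anti to N2 in the less crowded betaine, and C10 is a quaternary cyclobutane carbon, so C7 should migrate. The C1 carbonyl is deactivated by conjugation and flanked by a bridgehead, which is why step 8 precedes this step; one equivalent of AlMe3 is allowed for the more basic enone oxygen. The new ketone has quaternary C10 on one side and so can enolise only toward C8, which step 10 uses.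

Step 10
Reactants: 14 (1R,2R,7S,8R)-2,6,6,11-tetramethyltricyclo[5.4.0.0(2,8)]undec-10-ene-3,9-dione
Product: 15 (1R,2R,7S,8R)-2,6,6,11-tetramethyltricyclo[5.4.0.0(2,8)]undeca-4,10-diene-3,9-dione
Conditions: IBX (2.5 equiv), DMSO–fluorobenzene, 75 °C
Reagents that add atoms: none
Why: IBX dehydrogenation: the cycloheptanone enolises only toward C8 and quaternary C6 blocks further unsaturation, so the C7=C8 enone should be the only product.

Step 11
Reactants: 15 (1R,2R,7S,8R)-2,6,6,11-tetramethyltricyclo[5.4.0.0(2,8)]undeca-4,10-diene-3,9-dione
Product: 17 (1R,2R,5R,7S,8R)-5-hydroxy-2,6,6,11-tetramethyltricyclo[5.4.0.0(2,8)]undec-10-ene-3,9-dione, via C7 pinacol boronate 16 (not isolated)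
Conditions: B2pin2, CuCl (5 mol %), NaOt-Bu (10 mol %), (R)-1-[(S)-2-(diphenylphosphino)ferrocenyl]ethyldicyclohexylphosphine (6 mol %), MeOH, THF, rt; then NaBO3·4H2O, THF–H2O, rt
Reagents that add atoms: sodium perborate tetrahydrate (NaBO3·4H2O, source of the hydroxyl oxygen), [Na+].[Na+].O[B-]1(O)OO[B-](O)(O)OO1
Why: Copper-catalysed conjugate borylation of a cyclic enone and stereoretentive oxidation of the C–B bond, known for cyclohexenones and cycloheptenones. The β-monosubstituted C7=C8 enone should react before the hindered β,β-disubstituted C2=C3 enone. The bridge lies on a local mirror plane, so the chiral bisphosphine and not the substrate should decide the face; the Re face of C7 (the C4 side) gives 7R.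

Step 12
Reactants: 17 (1R,2R,5R,7S,8R)-5-hydroxy-2,6,6,11-tetramethyltricyclo[5.4.0.0(2,8)]undec-10-ene-3,9-dione
Product: 18 (1R,2R,3R,5R,7S,8R)-3-hydroxy-2,6,6,11-tetramethyl-9-oxotricyclo[5.4.0.0(2,8)]undec-10-en-5-yl 3-methylbutanoate
Conditions: 3-methylbutanal (6 equiv), SmI2 (0.3 equiv), THF, −10 °C
Reagents that add atoms: 3-methylbutanal, CC(C)CC=O
Why: Evans–Tishchenko reaction: the C7 hydroxyl forms a hemiacetal with the aldehyde, trivalent samarium bridges it to the C9 carbonyl, and hydride is delivered to C9 from the side of the C7 oxygen. This should give the 7,9-anti relationship (9R) and at once place the isovalerate on O7 and leave O9 free. The C1 carbonyl has no β-hydroxyl and is not reduced.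

Step 13
Reactants: 18 (1R,2R,3R,5R,7S,8R)-3-hydroxy-2,6,6,11-tetramethyl-9-oxotricyclo[5.4.0.0(2,8)]undec-10-en-5-yl 3-methylbutanoate
Product: 19 (1R,2R,3R,5R,7S,8R)-2,6,6,11-tetramethyl-5-[(3-methylbutanoyl)oxy]-9-oxotricyclo[5.4.0.0(2,8)]undec-10-en-3-yl (2E)-2-methylbut-2-enoate
Conditions: (E)-2-methylbut-2-enoyl chloride, DMAP, Et3N, CH2Cl2, 0 to 40 °C
Reagents that add atoms: (E)-2-methylbut-2-enoyl chloride, C/C=C(\C)C(=O)Cl
Why: DMAP-catalysed acylation of the hindered C9 alcohol with the acid chloride. The E-tigloyl group is the stable geometric isomer, and the trans-placed O7 ester cannot migrate to O9.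

Compound list

1 | but-3-en-2-one | CC(=O)C=C | starting material
2 | 2-[tri(propan-2-yl)silyloxy]buta-1,3-diene | C=CC(=C)O[Si](C(C)C)(C(C)C)C(C)C | intermediate
3 | 2,5-dimethylcyclohexa-2,5-diene-1,4-dione | CC1=CC(=O)C(C)=CC1=O | starting material
4 | (4aS,8aR)-2,4a-dimethyl-6-[tri(propan-2-yl)silyloxy]-4a,5,8,8a-tetrahydronaphthalene-1,4-dione | CC1=CC(=O)[C@@]2(C)CC(O[Si](C(C)C)(C(C)C)C(C)C)=CC[C@H]2C1=O | intermediate
5 | (4R,4aR,8aS)-4-hydroxy-3,8a-dimethyl-7-[tri(propan-2-yl)silyloxy]-4a,5,8,8a-tetrahydronaphthalen-1(4H)-one | CC1=CC(=O)[C@@]2(C)CC(O[Si](C(C)C)(C(C)C)C(C)C)=CC[C@H]2[C@H]1O | intermediate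
6 | (4R,4aR,8aS)-4-hydroxy-3,8a-dimethyl-4,4a,8,8a-tetrahydronaphthalene-1,7-dione | CC1=CC(=O)[C@@]2(C)CC(=O)C=C[C@H]2[C@H]1O | intermediate
7 | (4S,4aR,8aS)-4-bromo-3,8a-dimethyl-4,4a,8,8a-tetrahydronaphthalene-1,7-dione | CC1=CC(=O)[C@@]2(C)CC(=O)C=C[C@H]2[C@@H]1Br | intermediate
8 | lithium C11 (cross-conjugated) enolate of 7 | CC1=CC(=O)[C@@]2(C)C=C(O[Li])C=C[C@H]2[C@@H]1Br | intermediate
9 | (1S,2R,6S,7R)-2,5-dimethyltricyclo[4.4.0.0(2,7)]deca-4,9-diene-3,8-dione | O=C1C=C(C)[C@@H]2[C@H]3C(=O)C=C[C@@H]2[C@]31C | intermediate
10 | bis(trimethylsilyl enol ether) of 11 (C1=C2 and C9=C7 enol ethers) | C[Si](C)(C)OC1=CC(C)(C)[C@@H]2[C@H]3C(O[Si](C)(C)C)=C[C@@H](C)[C@@H]2[C@]31C | intermediate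
11 | (1S,2R,6S,7R,10R)-2,5,5,10-tetramethyltricyclo[4.4.0.0(2,7)]decane-3,8-dione | O=C1CC(C)(C)[C@@H]2[C@H]3C(=O)C[C@@H](C)[C@@H]2[C@]31C | intermediate
12 | (1S,2R,6R,7R)-5,7,10,10-tetramethyltricyclo[4.4.0.0(2,7)]dec-4-ene-3,8-dione | O=C1CC(C)(C)[C@@H]2[C@H]3C(=O)C=C(C)[C@@H]2[C@]31C | intermediate
13 | C8-trimethylsilyl derivative of 14 (C8 epimers) | O=C1C([Si](C)(C)C)CC(C)(C)[C@@H]2[C@H]3C(=O)C=C(C)[C@@H]2[C@]31C | intermediate
14 | (1R,2R,7S,8R)-2,6,6,11-tetramethyltricyclo[5.4.0.0(2,8)]undec-10-ene-3,9-dione | O=C1CCC(C)(C)[C@@H]2[C@H]3C(=O)C=C(C)[C@@H]2[C@]31C | intermediate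
15 | (1R,2R,7S,8R)-2,6,6,11-tetramethyltricyclo[5.4.0.0(2,8)]undeca-4,10-diene-3,9-dione | O=C1C=CC(C)(C)[C@@H]2[C@H]3C(=O)C=C(C)[C@@H]2[C@]31C | intermediate
16 | (1R,2R,5R,7S,8R)-2,6,6,11-tetramethyl-5-(4,4,5,5-tetramethyl-1,3,2-dioxaborolan-2-yl)tricyclo[5.4.0.0(2,8)]undec-10-ene-3,9-dione | O=C1C[C@@H](B2OC(C)(C)C(C)(C)O2)C(C)(C)[C@@H]2[C@H]3C(=O)C=C(C)[C@@H]2[C@]31C | intermediate
17 | (1R,2R,5R,7S,8R)-5-hydroxy-2,6,6,11-tetramethyltricyclo[5.4.0.0(2,8)]undec-10-ene-3,9-dione | O=C1C[C@@H](O)C(C)(C)[C@@H]2[C@H]3C(=O)C=C(C)[C@@H]2[C@]31C | intermediate
18 | (1R,2R,3R,5R,7S,8R)-3-hydroxy-2,6,6,11-tetramethyl-9-oxotricyclo[5.4.0.0(2,8)]undec-10-en-5-yl 3-methylbutanoate | O[C@@H]1C[C@@H](OC(=O)CC(C)C)C(C)(C)[C@@H]2[C@H]3C(=O)C=C(C)[C@@H]2[C@]31C | intermediate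
19 | (1R,2R,3R,5R,7S,8R)-2,6,6,11-tetramethyl-5-[(3-methylbutanoyl)oxy]-9-oxotricyclo[5.4.0.0(2,8)]undec-10-en-3-yl (2E)-2-methylbut-2-enoate | C/C=C(\C)C(=O)O[C@@H]1C[C@@H](OC(=O)CC(C)C)C(C)(C)[C@@H]2[C@H]3C(=O)C=C(C)[C@@H]2[C@]31C | target

Total step count: 13. Longest linear sequence: 13 steps, from 1 through 2 to 19 (3 enters at step 2). No protecting groups are used.

Steps least certain to work

Step 9 (key step). The most likely failure is loss of chemoselectivity or reactivity. The C9 carbonyl is hindered on both sides, and the Lewis acid binds the more basic enone oxygen first, so slow addition, attack at C1, a second insertion or epoxide formation could compete; migration of C10 is the lesser risk. The fallback sets out from 12 and changes the insertion method. Kinetic silylation (LDA, TMSCl, THF, −78 °C) can only give the C9–C7 trimethylsilyl enol ether F1. Cyclopropanation with Et2Zn and CH2I2 gives the siloxycyclopropane F2. FeCl3 in DMF cleaves the internal cyclopropane bond to the ring-expanded 7-chloro ketone F3, and NaOAc in MeOH eliminates HCl. This returns to the route at 15 and makes step 10 unnecessary.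

Step 6. The most likely failure is loss of bromide before ring closure: deprotonation at C4 (γ to the C1 enone) followed by vinylogous elimination would give a fully conjugated trienedione. Conjugate addition of the enolate to C6 or intermolecular reaction could also intervene. The fallback sets out from 7 and separates enolate formation from ring closure. LDA with TMSCl present at −78 °C traps the kinetic enolate as the trimethylsilyl dienol ether F4. After removal of amine and salts, tetrabutylammonium difluorotriphenylsilicate in THF (−40 to 0 °C) releases the enolate without base. It returns to the route at 9.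

Step 2. The most likely failure is erosion of enantioselectivity or acid-induced decomposition of the silyloxydiene by the strongly acidic catalyst. The fallback sets out from 2 and 3. BF3·OEt2 in CH2Cl2 at −78 °C keeps the Lewis-acid orientation but gives the racemate, that is 4 together with its mirror image F5. Preparative chromatography on a chiral stationary phase removes F5. It returns to the route at 4.

Step 4. The most likely failure is slow silicon-to-palladium exchange of the bulky triisopropylsilyl enol ether, with oxidation of the allylic alcohol taking over at higher temperature. The fallback sets out from 5. PhSeCl in CH2Cl2 at −78 °C gives the 2-(phenylselanyl) ketone F6, and H2O2 with pyridine effects selenoxide syn-elimination toward C3. It returns to the route at 6.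

Step 11. The most likely failure is poor facial selectivity: if the ligand does not override the very small substrate bias, a mixture of C7 epimers results. The fallback sets out from 15. Amine-catalysed asymmetric epoxidation (9-amino-9-deoxy-epi-quinine bis(trifluoroacetate), 50 % H2O2, dioxane) gives the 7,8-epoxy ketone F7 with oxygen on the C4 side. Reductive opening at the α-carbon with (PhSe)2 and NaBH4 in EtOH–AcOH follows. It returns to the route at 17.

Step 12. The most likely failure is slow hemiacetal formation at the neopentyl C7 hydroxyl, or reduction of the enone by divalent samarium before the active trivalent catalyst has formed. The fallback sets out from 17 and separates reduction from acylation. Me4NBH(OAc)3 in MeCN–AcOH at −20 °C gives the 7,9-anti diol F8 by hydroxyl-directed hydride delivery. One equivalent of (E)-2-methylbut-2-enoyl chloride in pyridine should acylate O9 first, since its quaternary neighbour is tied back in the cyclobutane, giving the 9-tiglate F9. 3-Methylbutanoic anhydride with DMAP then closes the sequence at 19. If O7 proves the more reactive hydroxyl, the acylating agents are used in the reverse order and the sequence passes through 18 and step 13.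

Further compounds

F1 | step 9 | trimethylsilyl enol ether of 12 at C9 (C9=C7), ring configuration as in 12 | C[Si](C)(C)OC1=CC(C)(C)[C@@H]2[C@H]3C(=O)C=C(C)[C@@H]2[C@]31C
F2 | step 9 | siloxycyclopropane from F1 (CH2 bridging C9 and C7), ring configuration as in 12 | C[Si](C)(C)OC12CC1C(C)(C)[C@@H]1[C@H]3C(=O)C=C(C)[C@@H]1[C@]32C
F3 | step 9 | 7-chloro derivative of 14 (5-chloro-2,6,6,11-tetramethyltricyclo[5.4.0.0(2,8)]undec-10-ene-3,9-dione) | O=C1CC(Cl)C(C)(C)[C@@H]2[C@H]3C(=O)C=C(C)[C@@H]2[C@]31C
F4 | step 6 | trimethylsilyl dienol ether of 7 (C11=C1 enol ether) | CC1=CC(=O)[C@@]2(C)C=C(O[Si](C)(C)C)C=C[C@H]2[C@@H]1Br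
F5 | step 2 | (4aR,8aS)-2,4a-dimethyl-6-[tri(propan-2-yl)silyloxy]-4a,5,8,8a-tetrahydronaphthalene-1,4-dione (mirror image of 4) | CC1=CC(=O)[C@]2(C)CC(O[Si](C(C)C)(C(C)C)C(C)C)=CC[C@@H]2C1=O
F6 | step 4 | (4R,4aR,8aS)-4-hydroxy-3,8a-dimethyl-6-(phenylselanyl)-4,4a,5,6,8,8a-hexahydronaphthalene-1,7-dione | CC1=CC(=O)[C@@]2(C)CC(=O)C([Se]c3ccccc3)C[C@H]2[C@H]1O
F7 | step 11 | 7,8-epoxide of 15 (oxygen on the C4 side) | O=C1[C@H]2O[C@H]2C(C)(C)[C@@H]3[C@H]4C(=O)C=C(C)[C@@H]3[C@]41C
F8 | step 12 | (1R,2R,3R,5R,7S,8R)-3,5-dihydroxy-2,6,6,11-tetramethyltricyclo[5.4.0.0(2,8)]undec-10-en-9-one | O[C@@H]1C[C@@H](O)C(C)(C)[C@@H]2[C@H]3C(=O)C=C(C)[C@@H]2[C@]31C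
F9 | step 12 | (1R,2R,3R,5R,7S,8R)-5-hydroxy-2,6,6,11-tetramethyl-9-oxotricyclo[5.4.0.0(2,8)]undec-10-en-3-yl (2E)-2-methylbut-2-enoate | C/C=C(\C)C(=O)O[C@@H]1C[C@@H](O)C(C)(C)[C@@H]2[C@H]3C(=O)C=C(C)[C@@H]2[C@]31C
A1 | alternative 1 | 9-(tert-butyldimethylsilyloxy)-4-hydroxy-7-(triethylsilyloxy)longipinan-1-one ethane-1,2-diyl ketal | CC(C)(C)[Si](C)(C)O[C@@H]1C[C@@H](O[Si](CC)(CC)CC)C(C)(C)[C@@H]2[C@H]3C4(OCCO4)C[C@@H](C)[C@]2(O)[C@]31C
A2 | alternative 2 | methyl 3-acetyl-4-[1-(benzyloxy)-2-methylpropan-2-yl]-2-(2,2-dimethyl-1,3-dioxolan-4-yl)-2-methylcyclobutane-1-carboxylate | c1ccccc1COCC(C)(C)[C@@H]2[C@@H](C(=O)OC)[C@](C)([C@H]3COC(C)(C)O3)[C@H]2C(C)=O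
A3 | alternative 3 | 9-(tert-butyldimethylsilyloxy)-7-(4-methoxybenzyloxy)longipin-2-en-1-one | CC(C)(C)[Si](C)(C)O[C@@H]1C[C@@H](OCc4ccc(OC)cc4)C(C)(C)[C@@H]2[C@H]3C(=O)C=C(C)[C@@H]2[C@]31C
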